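**Plan**
Retrosynthesis: the C1–aryl bond to the guaiacyl ring is cut first (aryl Grignard reagent onto a C1 aldehyde, with the benzylic oxygen removed afterwards). Then the two aldol bonds C2–C3 and C4–C5 are cut, leaving 3-(4-hydroxy-3,5-dimethoxyphenyl)propanal (C5–C7 plus the syringyl ring) and two acetaldehydes (C3–C4 and C1–C2).
Enabling feature: the acyclic chain between the two benzene rings carries C3(OH)–C4H2–C5(OH) with unsubstituted C2H2 and C4H2. With C1 as latent aldehyde carbon, this is the 3,5-dihydroxyaldehyde pattern that a 2-deoxyribose-5-phosphate aldolase (DERA) builds from acetaldehyde units.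
Forward: sinapaldehyde is hydrogenated to the propanal. The aldolase forms C4–C5, then C2–C3, and the product closes to a temporary oxane (lactol) ring. The guaiacyl Grignard reagent opens that ring at C1, and hydrogenolysis removes the C1 hydroxyl and the benzyl ether.
Stereochemistry: C5 (R) and C3 (S in the target, R while C1 is oxygenated, same spatial arrangement) come only from the fixed Si-face selectivity of the enzyme in both additions. The anomeric centre and the transient C1 carbinol are erased.

Key step: step 2

Assumption: the aldolase is an acetaldehyde-tolerant DERA (E. coli Cys47→Met background or a homologue), picked from a panel of wild-type and engineered enzymes for activity on 3-arylpropanals. Its facial selectivity is taken to be that of the native enzyme. Chain atoms are numbered C1 (guaiacyl end) to C7 (syringyl end) throughout.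

Step 1
Reactants: 1 (E)-sinapaldehyde [(E)-3-(4-hydroxy-3,5-dimethoxyphenyl)prop-2-enal]
Product: 2 3-(4-hydroxy-3,5-dimethoxyphenyl)propanal
Conditions: H2 (1 atm), 5% Pd/C, EtOAc, rt; stopped after 1 equiv H2
Reagents that add atoms: none
Why: Chemoselective heterogeneous catalytic hydrogenation of an enal, in which Pd saturates the conjugated C=C much faster than it reduces the resulting aliphatic aldehyde or the arene, so CHO, phenol and OMe groups should survive; no stereocentre is formed.

Step 2
Reactants: 2 3-(4-hydroxy-3,5-dimethoxyphenyl)propanal; 3 acetaldehyde (two molecules are incorporated)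
Product: 6 (4R,6R)-6-[2-(4-hydroxy-3,5-dimethoxyphenyl)ethyl]oxane-2,4-diol (anomer mixture at C2), via (3R)-3-hydroxy-5-(4-hydroxy-3,5-dimethoxyphenyl)pentanal 4 (not isolated), via (3R,5R)-3,5-dihydroxy-7-(4-hydroxy-3,5-dimethoxyphenyl)heptanal 5 (not isolated)
Conditions: DERA (Cys47→Met type, acceptor-screened variant, cell-free extract), 3 (3 equiv, syringe-pump feed), 0.1 M triethanolamine buffer pH 7.5, DMSO (10% v/v), 25 °C, N2, dark; MeCN precipitation of protein, EtOAc extraction
Reagents that add atoms: none
Why: The active-site lysine (Lys167 in the E. coli enzyme) condenses with 3 to an enamine that adds to the carbonyl of bound 2 (C4–C5 bond); hydrolysis of the iminium releases 4, which is bound again as acceptor for a second enamine addition (C2–C3 bond) to give 5. The closest known reaction type is the DERA tandem aldol that turns chloroacetaldehyde, 3-azidopropanal and 3-(acylamino)- or 3-phthalimidopropanals plus two acetaldehydes into 2,4,6-trideoxyhexose lactols, so β-substituted propanals with an aromatic terminus are an established acceptor class. The one ring closes by hemiacetalisation, O5 attacking C1 (6-exo-trig), which pulls the reversible aldol steps forward and masks the aldehyde so that no third addition occurs. C5 (first addition) and C3 (second addition) are both set by the enzyme alone, which delivers the enamine to the Si face of each acceptor carbonyl and so gives R at both centres, i.e. the syn-diol with 4-OH and the C6 side chain trans on the oxane; the anomeric carbon stays a mixture and is erased in step 4. The step needs donor/acceptor chemoselectivity and must outrun self-addition of 3: the narrow donor site admits only 3, while 2 is an unbranched, α-unsubstituted and achiral aldehyde that can act only as acceptor and offers no substrate bias to oppose the enzyme, and slow feeding of 3 keeps 2 and 4 the prevailing acceptors. The free phenol together with the DMSO cosolvent keeps 2 dissolved, and the Cys47→Met background prevents inactivation by crotonaldehyde formed from 3.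

Step 3
Reactants: 7 4-bromo-2-methoxyphenol
Product: 8 1-(benzyloxy)-4-bromo-2-methoxybenzene
Conditions: BnBr, K2CO3, DMF, rt
Reagents that add atoms: benzyl bromide, BrCc1ccccc1
Why: Williamson ether synthesis on the phenoxide; the benzyl ether removes the acidic proton before magnesium insertion and is later cleaved in the same hydrogenolysis that removes the C1 hydroxyl.

Step 4
Reactants: 8 1-(benzyloxy)-4-bromo-2-methoxybenzene (5 equiv); 6 (4R,6R)-6-[2-(4-hydroxy-3,5-dimethoxyphenyl)ethyl]oxane-2,4-diol
Product: 10 (1RS,3R,5R)-1-[4-(benzyloxy)-3-methoxyphenyl]-7-(4-hydroxy-3,5-dimethoxyphenyl)heptane-1,3,5-triol (epimer mixture at C1), via [4-(benzyloxy)-3-methoxyphenyl]magnesium bromide 9 (not isolated)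
Conditions: 8, Mg turnings, LiCl, THF, rt (gives 9); then 6 in THF, 0 °C to rt; aq NH4Cl
Reagents that add atoms: magnesium, [Mg] (held only in 9; it leaves as a salt on work-up)
Why: Grignard addition to the ring-chain tautomer of a lactol, in which three equivalents of 9 deprotonate the phenol, the 4-OH and the anomeric OH, the magnesium lactolate opens to the alkoxide form of aldehyde 5 and a further equivalent adds to C1; the C1 carbinol forms as an epimer mixture, which does not matter because C1 becomes CH2, and C3 and C5 are not touched.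

Step 5
Reactants: 10 (1RS,3R,5R)-1-[4-(benzyloxy)-3-methoxyphenyl]-7-(4-hydroxy-3,5-dimethoxyphenyl)heptane-1,3,5-triol
Product: 12 (3S,5R)-1-(4-hydroxy-3-methoxyphenyl)-7-(4-hydroxy-3,5-dimethoxyphenyl)heptane-3,5-diol (target), via (1RS,3R,5R)-1-(4-hydroxy-3-methoxyphenyl)-7-(4-hydroxy-3,5-dimethoxyphenyl)heptane-1,3,5-triol 11 (not isolated)
Conditions: H2 (4 bar), 10% Pd/C, EtOH–AcOH (4:1), 40 °C
Reagents that add atoms: none
Why: Catalytic hydrogenolysis, in which the O-benzyl ether is cleaved first to 11 and the activated p-hydroxybenzylic C1–OH is then cleaved under mild acid assistance, whereas the non-benzylic C3 and C5 carbinols are inert, so both stereocentres are retained (C3 changes descriptor from R to S only because C2 loses CIP rank).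

**Compound list**
1 | (E)-sinapaldehyde, (E)-3-(4-hydroxy-3,5-dimethoxyphenyl)prop-2-enal | COc1cc(/C=C/C=O)cc(OC)c1O | starting material
2 | 3-(4-hydroxy-3,5-dimethoxyphenyl)propanal | COc1cc(CCC=O)cc(OC)c1O | intermediate
3 | acetaldehyde | CC=O | starting material
4 | (3R)-3-hydroxy-5-(4-hydroxy-3,5-dimethoxyphenyl)pentanal | O=CC[C@H](O)CCc1cc(OC)c(O)c(OC)c1 | intermediate
5 | (3R,5R)-3,5-dihydroxy-7-(4-hydroxy-3,5-dimethoxyphenyl)heptanal | O=CC[C@H](O)C[C@H](O)CCc1cc(OC)c(O)c(OC)c1 | intermediate
6 | (4R,6R)-6-[2-(4-hydroxy-3,5-dimethoxyphenyl)ethyl]oxane-2,4-diol (anomer mixture) | OC1C[C@H](O)C[C@@H](CCc2cc(OC)c(O)c(OC)c2)O1 | intermediate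
7 | 4-bromo-2-methoxyphenol | COc1cc(Br)ccc1O | starting material
8 | 1-(benzyloxy)-4-bromo-2-methoxybenzene | COc1cc(Br)ccc1OCc1ccccc1 | intermediate
9 | [4-(benzyloxy)-3-methoxyphenyl]magnesium bromide | COc1cc([Mg]Br)ccc1OCc1ccccc1 | intermediate
10 | (1RS,3R,5R)-1-[4-(benzyloxy)-3-methoxyphenyl]-7-(4-hydroxy-3,5-dimethoxyphenyl)heptane-1,3,5-triol | COc1cc(C(O)C[C@H](O)C[C@H](O)CCc2cc(OC)c(O)c(OC)c2)ccc1OCc1ccccc1 | intermediate
11 | (1RS,3R,5R)-1-(4-hydroxy-3-methoxyphenyl)-7-(4-hydroxy-3,5-dimethoxyphenyl)heptane-1,3,5-triol | COc1cc(C(O)C[C@H](O)C[C@H](O)CCc2cc(OC)c(O)c(OC)c2)ccc1O | intermediate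
12 | (3S,5R)-1-(4-hydroxy-3-methoxyphenyl)-7-(4-hydroxy-3,5-dimethoxyphenyl)heptane-3,5-diol | COc1cc(CC[C@H](O)C[C@H](O)CCc2cc(OC)c(O)c(OC)c2)ccc1O | target

Total step count: 5
Longest linear sequence: 4 (steps 1, 2, 4, 5)

**Steps most likely to fail**

Step 2. The bulky, hydrophobic acceptor may bind or turn over poorly. The sequence may stall after the first addition, self-addition of acetaldehyde may consume the donor, or the enzyme may be inactivated before conversion is complete.
- The fallback sets out from 2 and builds the same lactol by chemical catalysis. The free phenol is carried through with an extra equivalent of base or hydride where needed.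
- A Roskamp reaction (ethyl diazoacetate, cat. SnCl2, CH2Cl2) should give ethyl 5-(4-hydroxy-3,5-dimethoxyphenyl)-3-oxopentanoate F1.
- Noyori hydrogenation with (R)-BINAP–Ru in EtOH sets C5 and should give ethyl (3R)-3-hydroxy-5-(4-hydroxy-3,5-dimethoxyphenyl)pentanoate F2.
- Claisen condensation with excess lithium enolate of tert-butyl acetate should give tert-butyl (5R)-5-hydroxy-7-(4-hydroxy-3,5-dimethoxyphenyl)-3-oxoheptanoate F3.
- Narasaka–Prasad reduction (Et2BOMe, NaBH4, THF–MeOH, −78 °C) sets C3 syn to C5 through the boron chelate and should give tert-butyl (3R,5R)-3,5-dihydroxy-7-(4-hydroxy-3,5-dimethoxyphenyl)heptanoate F4.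
- TFA in CH2Cl2 should close (4R,6R)-4-hydroxy-6-[2-(4-hydroxy-3,5-dimethoxyphenyl)ethyl]oxan-2-one F5.
- DIBAL-H at −78 °C reduces the lactone, and the fallback comes back to the route at 6.

Step 4. The polyanionic magnesium salt may precipitate before the ring opens. The β-alkoxy aldehyde may undergo retro-aldol cleavage or β-elimination under the basic conditions, and proton transfer uses up much of the reagent.
- The fallback sets out from 6 and reverses the polarity of C1, so that no carbonyl addition and no benzylic oxygen are involved.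
- NaBH4 in MeOH should give (3S,5R)-7-(4-hydroxy-3,5-dimethoxyphenyl)heptane-1,3,5-triol F6.
- An Appel reaction selective for the primary alcohol (CBr4, PPh3, 0 °C) should give (3R,5R)-1-bromo-7-(4-hydroxy-3,5-dimethoxyphenyl)heptane-3,5-diol F7.
- Nickel-catalysed reductive cross-electrophile coupling of F7 with aryl bromide 8 (NiI2, 4,4′-dimethoxy-2,2′-bipyridine, NaI, Zn, DMPU, 60 °C) tolerates hydroxyl groups. It should give (3S,5R)-1-[4-(benzyloxy)-3-methoxyphenyl]-7-(4-hydroxy-3,5-dimethoxyphenyl)heptane-3,5-diol F8.
- Neutral hydrogenolysis of the benzyl ether (H2, Pd/C, EtOH) brings the fallback back to the route at 12.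

Step 5. Three processes could interfere.
- Cleavage of the benzylic C–O bond may stall after debenzylation.
- The acid-assisted benzylic cation may be captured by O5 with ring closure.
- Elimination toward C2 may make the C3 oxygen allylic, with loss or epimerisation at C3.

The fallback sets out from 10, masks all internal nucleophiles and turns the C1 oxygen into a better leaving group, so that no acid is needed.
- Peracetylation (Ac2O, pyridine, DMAP) should give (1RS,3R,5R)-7-(4-acetoxy-3,5-dimethoxyphenyl)-1-[4-(benzyloxy)-3-methoxyphenyl]heptane-1,3,5-triyl triacetate F9.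
- Neutral hydrogenolysis (H2, Pd/C, EtOAc) cleaves the benzylic acetate and the benzyl ether. It should give (3S,5R)-7-(4-acetoxy-3,5-dimethoxyphenyl)-1-(4-hydroxy-3-methoxyphenyl)heptane-3,5-diyl diacetate F10.
- Methanolysis (K2CO3, MeOH) removes the three acetates, and the fallback comes back to the route at 12.

**Further compounds**
F1 | step 2 | ethyl 5-(4-hydroxy-3,5-dimethoxyphenyl)-3-oxopentanoate | CCOC(=O)CC(=O)CCc1cc(OC)c(O)c(OC)c1
F2 | step 2 | ethyl (3R)-3-hydroxy-5-(4-hydroxy-3,5-dimethoxyphenyl)pentanoate | CCOC(=O)C[C@H](O)CCc1cc(OC)c(O)c(OC)c1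
F3 | step 2 | tert-butyl (5R)-5-hydroxy-7-(4-hydroxy-3,5-dimethoxyphenyl)-3-oxoheptanoate | CC(C)(C)OC(=O)CC(=O)C[C@H](O)CCc1cc(OC)c(O)c(OC)c1
F4 | step 2 | tert-butyl (3R,5R)-3,5-dihydroxy-7-(4-hydroxy-3,5-dimethoxyphenyl)heptanoate | CC(C)(C)OC(=O)C[C@H](O)C[C@H](O)CCc1cc(OC)c(O)c(OC)c1
F5 | step 2 | (4R,6R)-4-hydroxy-6-[2-(4-hydroxy-3,5-dimethoxyphenyl)ethyl]oxan-2-one | O=C1C[C@H](O)C[C@@H](CCc2cc(OC)c(O)c(OC)c2)O1
F6 | step 4 | (3S,5R)-7-(4-hydroxy-3,5-dimethoxyphenyl)heptane-1,3,5-triol | OCC[C@H](O)C[C@H](O)CCc1cc(OC)c(O)c(OC)c1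
F7 | step 4 | (3R,5R)-1-bromo-7-(4-hydroxy-3,5-dimethoxyphenyl)heptane-3,5-diol | BrCC[C@H](O)C[C@H](O)CCc1cc(OC)c(O)c(OC)c1
F8 | step 4 | (3S,5R)-1-[4-(benzyloxy)-3-methoxyphenyl]-7-(4-hydroxy-3,5-dimethoxyphenyl)heptane-3,5-diol | COc1cc(CC[C@H](O)C[C@H](O)CCc2cc(OC)c(O)c(OC)c2)ccc1OCc1ccccc1
F9 | step 5 | (1RS,3R,5R)-7-(4-acetoxy-3,5-dimethoxyphenyl)-1-[4-(benzyloxy)-3-methoxyphenyl]heptane-1,3,5-triyl triacetate | COc1cc(C(OC(C)=O)C[C@H](OC(C)=O)C[C@H](OC(C)=O)CCc2cc(OC)c(OC(C)=O)c(OC)c2)ccc1OCc1ccccc1
F10 | step 5 | (3S,5R)-7-(4-acetoxy-3,5-dimethoxyphenyl)-1-(4-hydroxy-3-methoxyphenyl)heptane-3,5-diyl diacetate | COc1cc(CC[C@H](OC(C)=O)C[C@H](OC(C)=O)CCc2cc(OC)c(OC(C)=O)c(OC)c2)ccc1O
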